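**Retrosynthetic overview** (azulene numbering)
1. Ester C4–O: target ⇒ diol 14 + a benzodioxinone salicyloyl donor; the 4S carbinol ⇒ C4 ketone by hydroxyl-directed reduction.
2. Five-membered ring: ketol ⇒ 3,6-dimethylcyclohepta-2,5-dienone + 1-isopropylcyclopropanol. C1–C8a joins the β-carbon of a ketone homoenolate to the β-carbon of the enone; C3–C3a follows by aldol in the same flask.
3. Seven-membered ring: dienone ⇒ cyclopropanation/FeCl3 ring expansion of the Birch-derived silyl dienol ether of 2,5-dimethylphenol; cyclopropanol ⇒ methyl isobutyrate.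
4. Ring order: seven-membered ring first (ring expansion), five-membered ring second (annulation).

Assumption: the SMILES is read as the (3R,3aS,4S,8aR) salicylate (trans-fused, 3-OH syn to the angular methyl, 4-O anti to it).

**Step 1**
Reactants: 1 2,5-dimethylphenol
Product: 2 tert-butyl(2,5-dimethylphenoxy)dimethylsilane
Conditions: TBSCl, imidazole, DMF, rt
Reagents that add atoms: tert-butyldimethylsilyl chloride, CC(C)(C)[Si](C)(C)Cl
Why: Imidazole-assisted silylation of a phenol; no stereocentre is involved, and the silyl ether later becomes the silyl enol ether needed for ring expansion.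

**Step 2**
Reactants: 2 tert-butyl(2,5-dimethylphenoxy)dimethylsilane
Product: 3 tert-butyl[(2,5-dimethylcyclohexa-1,4-dien-1-yl)oxy]dimethylsilane
Conditions: Li, NH3(l)/THF, t-BuOH, −78 to −33 °C; then MeOH
Reagents that add atoms: none
Why: Birch reduction of an aryl silyl ether protonates the two unsubstituted positions C3 and C6, so oxygen and both methyl groups stay on sp2 carbons and the tetrasubstituted silyl enol ether is regiodefined.

**Step 3**
Reactants: 3 tert-butyl[(2,5-dimethylcyclohexa-1,4-dien-1-yl)oxy]dimethylsilane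
Product: 4 tert-butyl[(3,6-dimethylbicyclo[4.1.0]hept-3-en-1-yl)oxy]dimethylsilane (racemic)
Conditions: Et2Zn, CH2I2, CH2Cl2, 0 °C
Reagents that add atoms: diiodomethane, ICI
Why: Simmons–Smith cyclopropanation, in which the electrophilic zinc carbenoid reacts faster with the electron-rich silyl enol ether than with the isolated trisubstituted alkene; the racemic cis-fused stereocentres are erased in step 4.

**Step 4**
Reactants: 4 tert-butyl[(3,6-dimethylbicyclo[4.1.0]hept-3-en-1-yl)oxy]dimethylsilane
Product: 6 3,6-dimethylcyclohepta-2,5-dien-1-one, via chloro ketone 5 (not isolated)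
Conditions: FeCl3, DMF, 0 °C; then NaOAc, MeOH, rt
Reagents that add atoms: none
Why: Ito–Saegusa one-carbon ring expansion: FeCl3 oxidises the siloxycyclopropane, the internal bond cleaves to the ring-expanded tertiary β-keto radical, which is chlorinated to 5, and acetate-induced E1cB loss of HCl gives the β-methyl enone with the second alkene β,γ to the carbonyl.

**Step 5**
Reactants: 7 methyl 2-methylpropanoate
Product: 8 1-(propan-2-yl)cyclopropan-1-ol
Conditions: EtMgBr, Ti(OiPr)4 (20 mol%), Et2O, 0 °C to rt; then aq NH4Cl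
Reagents that add atoms: ethylmagnesium bromide, CC[Mg]Br
Why: Kulinkovich cyclopropanation, in which the titanacyclopropane formed from EtMgBr and Ti(OiPr)4 acts as a 1,2-dicarbanion toward the ester and delivers the cyclopropanol, a latent ketone homoenolate.

**Step 6**
Reactants: 6 3,6-dimethylcyclohepta-2,5-dien-1-one; 8 1-(propan-2-yl)cyclopropan-1-ol
Product: 13 (3R,3aR,8aR)-3-hydroxy-6,8a-dimethyl-3-(propan-2-yl)-2,3,3a,5,8,8a-hexahydroazulen-4(1H)-one, via zinc cyclopropanolate 9 (not isolated), via zinc homoenolate 10 (not isolated), via zinc enolate 11 (not isolated), via zinc aldolate 12 (not isolated)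
Conditions: 8 (1.6 equiv), Et2Zn (0.8 equiv), t-BuOMe, 0 °C to rt; then (CuOTf)2·C6H6 (5 mol%), chiral imidazolinium NHC precursor L* (6 mol%), 6 (1.0 equiv), 0 °C to rt, then 40 °C; aq NH4Cl
Reagents that add atoms: none
Why: Proposed new method: zinc cyclopropanolate 9 ring-opens to the β-zincio ketone 10 (a ketone homoenolate), which after transmetalation to the chiral NHC–copper alkyl adds to the Re face of C3 of enone 6 (ligand enantiomer chosen for this face), joining two carbons that are each β to a carbonyl and setting the 8aR quaternary centre; zinc enolate 11 then closes the five-membered ring by a 5-exo aldol onto the tethered isopropyl ketone, and because this ketone–ketone aldol is reversible the zinc-chelated trans-fused aldolate 12 (O3 syn to the ring C=O, i-Pr anti to the angular methyl, the natural daucane arrangement) is expected to accumulate, which fixes C3a and C3; the closest known reaction types are zinc-homoenolate conjugate addition of cyclopropanols to enones, copper–NHC-catalysed asymmetric conjugate addition of dialkylzincs to 3-methylcycloalk-2-enones, and copper-catalysed conjugate addition–aldol cyclisation.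

**Step 7**
Reactants: 13 (3R,3aR,8aR)-3-hydroxy-6,8a-dimethyl-3-(propan-2-yl)-2,3,3a,5,8,8a-hexahydroazulen-4(1H)-one
Product: 14 (3R,3aS,4S,8aR)-6,8a-dimethyl-3-(propan-2-yl)-1,2,3,3a,4,5,8,8a-octahydroazulene-3,4-diol
Conditions: Me4NBH(OAc)3, MeCN/AcOH (1:1), −30 to −20 °C
Reagents that add atoms: none
Why: Hydroxyl-directed (Evans–Saksena) reduction: the tertiary alcohol binds boron and hydride is delivered intramolecularly to the carbonyl face syn to the C3–O bond (the face of the angular methyl), giving the 1,3-anti diol with the 4S carbinol, whereas external hydride would attack the opposite face.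

**Step 8**
Reactants: 14 (3R,3aS,4S,8aR)-6,8a-dimethyl-3-(propan-2-yl)-1,2,3,3a,4,5,8,8a-octahydroazulene-3,4-diol; 15 2,2-dimethyl-4H-1,3-benzodioxin-4-one
Product: 16 (3R,3aS,4S,8aR)-3-hydroxy-6,8a-dimethyl-3-(propan-2-yl)-1,2,3,3a,4,5,8,8a-octahydroazulen-4-yl 2-hydroxybenzoate
Conditions: NaN(SiMe3)2 (1.1 equiv), THF, 0 °C to rt; then aq NH4Cl
Reagents that add atoms: none
Why: Alkoxide opening of the benzodioxinone (acyl substitution with expulsion of acetone) transfers the salicyloyl group to the less hindered secondary alkoxide and frees the phenol in the same operation, with retention at C4 and the tertiary alcohol untouched.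

**Compound list**
1 | 2,5-dimethylphenol | Cc1ccc(C)c(O)c1 | starting material
2 | tert-butyl(2,5-dimethylphenoxy)dimethylsilane | Cc1ccc(C)c(O[Si](C)(C)C(C)(C)C)c1 | intermediate
3 | tert-butyl[(2,5-dimethylcyclohexa-1,4-dien-1-yl)oxy]dimethylsilane | CC1=CCC(C)=C(O[Si](C)(C)C(C)(C)C)C1 | intermediate
4 | tert-butyl[(3,6-dimethylbicyclo[4.1.0]hept-3-en-1-yl)oxy]dimethylsilane (racemic, cis-fused; one enantiomer drawn) | CC1=CC[C@]2(C)C[C@]2(O[Si](C)(C)C(C)(C)C)C1 | intermediate
5 | 3-chloro-3,6-dimethylcyclohept-5-en-1-one (chloro ketone; racemic; not isolated) | CC1=CCC(C)(Cl)CC(=O)C1 | intermediate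
6 | 3,6-dimethylcyclohepta-2,5-dien-1-one | CC1=CC(=O)CC(C)=CC1 | intermediate
7 | methyl 2-methylpropanoate | COC(=O)C(C)C | starting material
8 | 1-(propan-2-yl)cyclopropan-1-ol | CC(C)C1(O)CC1 | intermediate
9 | zinc bis[1-(propan-2-yl)cyclopropan-1-olate] (zinc cyclopropanolate; not isolated) | CC(C)C1(CC1)O[Zn]OC1(CC1)C(C)C | intermediate
10 | (4-methyl-3-oxopentyl)zinc 1-(propan-2-yl)cyclopropan-1-olate (zinc homoenolate; not isolated) | CC(C)C(=O)CC[Zn]OC1(CC1)C(C)C | intermediate
11 | zinc (3R)-3,6-dimethyl-3-(4-methyl-3-oxopentyl)cyclohepta-1,5-dien-1-olate 1-(propan-2-yl)cyclopropan-1-olate (zinc enolate; not isolated) | CC1=CC[C@@](C)(CCC(=O)C(C)C)C=C(O[Zn]OC2(CC2)C(C)C)C1 | intermediate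
12 | zinc 3-alkoxide of 13 carrying one 1-(propan-2-yl)cyclopropan-1-olate (zinc aldolate; not isolated) | CC1=CC[C@@]2(C)CC[C@@](O[Zn]OC3(CC3)C(C)C)(C(C)C)[C@@H]2C(=O)C1 | intermediate
13 | (3R,3aR,8aR)-3-hydroxy-6,8a-dimethyl-3-(propan-2-yl)-2,3,3a,5,8,8a-hexahydroazulen-4(1H)-one | CC1=CC[C@@]2(C)CC[C@@](O)(C(C)C)[C@@H]2C(=O)C1 | intermediate
14 | (3R,3aS,4S,8aR)-6,8a-dimethyl-3-(propan-2-yl)-1,2,3,3a,4,5,8,8a-octahydroazulene-3,4-diol | CC1=CC[C@@]2(C)CC[C@@](O)(C(C)C)[C@@H]2[C@@H](O)C1 | intermediate
15 | 2,2-dimethyl-4H-1,3-benzodioxin-4-one | CC1(C)OC(=O)c2ccccc2O1 | starting material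
16 | (3R,3aS,4S,8aR)-3-hydroxy-6,8a-dimethyl-3-(propan-2-yl)-1,2,3,3a,4,5,8,8a-octahydroazulen-4-yl 2-hydroxybenzoate | CC1=CC[C@@]2(C)CC[C@@](O)(C(C)C)[C@@H]2[C@@H](OC(=O)c2ccccc2O)C1 | target

**Totals**
Total step count: 8. Longest linear sequence: 7 (steps 1, 2, 3, 4, 6, 7, 8 from 2,5-dimethylphenol); step 5 is a one-step branch.

**Steps most likely to fail**

Risk in step 6 (highest). The cascade is untested: the copper homoenolate may not form or may simply be protonated, face control at a β,β-disubstituted enone may be poor, and the zinc alkoxide may drift the skipped dienone into conjugation. The aldol closes kinetically to the cis-fused ring, so the trans fusion depends on retro-aldol equilibration; the trans preference is argued by analogy and is not proven for this ketol. The fallback separates the two bond formations and uses a preformed, protected homoenolate; it sets out from 8 and 6 and returns at 13. NBS opens cyclopropanol 8 to 1-bromo-4-methylpentan-3-one F1. Ketalisation with 2,2-dimethylpropane-1,3-diol (HC(OEt)3, TsOH) gives 2-(2-bromoethyl)-5,5-dimethyl-2-(propan-2-yl)-1,3-dioxane F2. Mg in THF converts it into {2-[5,5-dimethyl-2-(propan-2-yl)-1,3-dioxan-2-yl]ethyl}magnesium bromide F3. This Grignard reagent is added to 6 with Cu(OTf)2 and the chiral NHC (Et2O, 0 °C) to give (3R)-3-{2-[5,5-dimethyl-2-(propan-2-yl)-1,3-dioxan-2-yl]ethyl}-3,6-dimethylcyclohept-5-en-1-one F4. PPTS in wet acetone unmasks (3R)-3,6-dimethyl-3-(4-methyl-3-oxopentyl)cyclohept-5-en-1-one F5. A separately equilibrated aldol (KOt-Bu cat., t-BuOH/THF, 0 °C) then closes F5 to 13; this fixes reactivity and enantioselectivity but relies on the same trans preference.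

Risk in step 4. The oxidative opening must tolerate the second alkene, and the skipped dienone can isomerise into conjugation under the acetate elimination. The fallback replaces the radical-cation opening by a halocarbene ring expansion; it sets out from 3 and returns at 6. Chlorocarbenoid addition (CH2Cl2, MeLi, Et2O, −30 °C) to the silyl enol ether gives tert-butyl[(7-chloro-3,6-dimethylbicyclo[4.1.0]hept-3-en-1-yl)oxy]dimethylsilane F6. Gentle warming with Et3N in toluene triggers cyclopropyl-to-allyl cation opening with loss of the silyl group and gives 6 directly, without an acetate/methanol stage.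

Risk in step 7. Exchange of the hindered tertiary alcohol onto boron may be slow, so undirected hydride attack anti to the angular methyl would give the C4 epimer. The fallback accepts that epimer and corrects it during esterification; it sets out from 13 and returns at 16. NaBH4 (MeOH, 0 °C) gives (3R,3aS,4R,8aR)-6,8a-dimethyl-3-(propan-2-yl)-1,2,3,3a,4,5,8,8a-octahydroazulene-3,4-diol F7. Mitsunobu esterification with salicylic acid (PPh3, DIAD, THF) inverts C4 and gives 16 directly, bypassing 14 and 15.

**Further compounds**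
F1 | step 6 | 1-bromo-4-methylpentan-3-one | CC(C)C(=O)CCBr
F2 | step 6 | 2-(2-bromoethyl)-5,5-dimethyl-2-(propan-2-yl)-1,3-dioxane | CC(C)C1(CCBr)OCC(C)(C)CO1
F3 | step 6 | {2-[5,5-dimethyl-2-(propan-2-yl)-1,3-dioxan-2-yl]ethyl}magnesium bromide | CC(C)C1(CC[Mg]Br)OCC(C)(C)CO1
F4 | step 6 | (3R)-3-{2-[5,5-dimethyl-2-(propan-2-yl)-1,3-dioxan-2-yl]ethyl}-3,6-dimethylcyclohept-5-en-1-one | CC1=CC[C@@](C)(CCC2(C(C)C)OCC(C)(C)CO2)CC(=O)C1
F5 | step 6 | (3R)-3,6-dimethyl-3-(4-methyl-3-oxopentyl)cyclohept-5-en-1-one | CC1=CC[C@@](C)(CCC(=O)C(C)C)CC(=O)C1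
F6 | step 4 | tert-butyl[(7-chloro-3,6-dimethylbicyclo[4.1.0]hept-3-en-1-yl)oxy]dimethylsilane (racemic, mixture of chloro epimers) | CC1=CCC2(C)C(Cl)C2(O[Si](C)(C)C(C)(C)C)C1
F7 | step 7 | (3R,3aS,4R,8aR)-6,8a-dimethyl-3-(propan-2-yl)-1,2,3,3a,4,5,8,8a-octahydroazulene-3,4-diol | CC1=CC[C@@]2(C)CC[C@@](O)(C(C)C)[C@@H]2[C@H](O)C1
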